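**Plan**

1. Numbering used throughout (β = face of the C4 methyl): cycloheptene C1(CH3)=C2–C3–C4(CH3)–C5(H)–C6(O-aroyl)–C7, cyclopentane C4–C5–C8(OH)(i-Pr)–C9–C10(OH). The fusion bond C4–C5 lies between the C6 oxygen and the C8 carbinol. This is the retron of a semipinacol 1,2-shift of C4 from C6 to C5 in a cis-decalin (ring A: C1–C2–C3–C4–C6–C7; ring B: C4–C10–C9–C8–C5–C6) whose ring B is the carbon skeleton of thymoquinone.
2. The retrosynthesis cuts the C6–O ester bond, then C4–C5 (returned as C4–C6 of a decalin C6-hydroxy C5-mesylate), then C3–C4 and C6–C7 (Diels–Alder), which leads to thymoquinone and 2-methyl-3-(triisopropylsilyloxy)butadiene.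
3. Forward: ring A is annulated onto the quinone (ring B) by an enantioselective Diels–Alder reaction. Ring B is then oxygenated (C8–C9 epoxide to C8–OH, C10 carbinol, C5=C6 to the cis-diol). The shift contracts ring B to the cyclopentane and expands ring A to the cycloheptene; reduction, esterification and desilylation finish.
4. Stereochemistry: C4 from the chiral oxazaborolidinium catalyst; C8 from convex-face epoxidation of the cis-fused adduct; C10, the C5/C6 diol and finally C6 from reactions directed by the C8 hydroxyl; C5 of the target by inversion at the mesylate carbon during the shift.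
5. The C1=C2 alkene travels as an enol derivative (silyl enol ether, then vinyl triflate). This polarises the diene for regiocontrol and keeps the alkene inert to OsO4 until a palladium-catalysed formate reduction unveils it.

Key step: step 12

Assumption: the (S)-proline-derived oxazaborolidinium ion is taken to shield the quinone face that leads to the C4 configuration drawn for 4; if its sense of induction is the opposite, the (R)-catalyst is used and nothing else changes.

Step 1
Reactants: 1 3-methylbut-3-en-2-one
Product: 2 2-methyl-3-(triisopropylsilyloxy)buta-1,3-diene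
Conditions: iPr3SiOSO2CF3, Et3N, CH2Cl2, 0 °C
Reagents that add atoms: triisopropylsilyl trifluoromethanesulfonate, CC(C)[Si](C(C)C)(C(C)C)OS(=O)(=O)C(F)(F)F
Why: Silyl enol ether formation by soft enolisation: the silyl triflate activates the ketone and Et3N removes a methyl proton, which gives the 2-silyloxy diene; no stereocentre is formed.

Step 2
Reactants: 2 2-methyl-3-(triisopropylsilyloxy)buta-1,3-diene; 3 thymoquinone
Product: 4 cis-fused adduct 2-isopropyl-4a,7-dimethyl-6-(triisopropylsilyloxy)-4a,5,8,8a-tetrahydronaphthalene-1,4-dione (route locants: C5,C10-dione, C8=C9, ring A C1(CH3)=C2(OSi-iPr3), C4–CH3 and C6–H β)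
Conditions: (S)-3,3-diphenyl-1-(2-methylphenyl)tetrahydro-1H,3H-pyrrolo[1,2-c][1,3,2]oxazaborole (20 mol%), HN(SO2CF3)2 (17 mol%), CH2Cl2, −78 °C
Reagents that add atoms: none
Why: Enantioselective Diels–Alder reaction under chiral oxazaborolidinium Lewis acid catalysis: boron binds the C5 carbonyl at the lone pair next to C6–H (the C10 lone pair on that side is blocked by the C4 methyl), so the methyl-bearing C4=C6 bond reacts in preference to the isopropyl-bearing one, the silyl enol ether terminus of the diene bonds to the β-carbon C4 and the methyl-substituted terminus to C6, suprafacial addition places C4–CH3 and C6–H cis, and the catalyst blocks one face of the quinone and so sets the absolute configuration at C4.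

Step 3
Reactants: 4 cis-fused adduct
Product: 5 8β,9β-epoxide of 4 (epoxide oxygen cis to C4–CH3 and C6–H, isopropyl α)
Conditions: 30% H2O2, Na2CO3 (cat.), THF–MeOH, 0 °C
Reagents that add atoms: hydrogen peroxide, OO
Why: Weitz–Scheffer nucleophilic epoxidation attacks only the electron-poor enedione alkene, and hydroperoxide adds to C9 from the convex β face of the cis-fused bicycle (anti to ring A), which sets the C8–O bond β and leaves the silyl enol ether untouched.

Step 4
Reactants: 5 8β,9β-epoxide of 4
Product: 7 C5 enol triflate of 5, via potassium enolate 6 (not isolated)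
Conditions: KN(SiMe3)2, THF, −78 °C; then PhN(SO2CF3)2
Reagents that add atoms: N-phenylbis(trifluoromethanesulfonimide), O=S(=O)(N(c1ccccc1)S(=O)(=O)C(F)(F)F)C(F)(F)F
Why: Enol triflate formation: C6–H is the only enolisable position (C4 is quaternary, C9 is an oxirane carbon), so the potassium enolate forms regiospecifically and is sulfonylated on oxygen; the C6 stereocentre is erased on purpose and C4, C8 and C9 are untouched.

Step 5
Reactants: 7 C5 enol triflate of 5
Product: 8 β-hydroxy ketone (C8–OH β, C9H2, C10 ketone, C5(OTf)=C6)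
Conditions: SmI2, THF–MeOH, −90 °C
Reagents that add atoms: none
Why: Reductive opening of an α,β-epoxy ketone by divalent samarium: electron transfer to the C10 ketone and cleavage of the adjacent C9–O bond give, after protonation by MeOH, the β-hydroxy ketone with the C8–O bond and its β configuration intact, while the vinyl triflate and the silyl enol ether do not react at this temperature.

Step 6
Reactants: 8 β-hydroxy ketone
Product: 9 8β,10α-diol
Conditions: Me4NBH(OAc)3, AcOH–MeCN, −30 °C
Reagents that add atoms: none
Why: Evans–Saksena reduction: the C8 hydroxyl exchanges onto boron and delivers hydride within the molecule to the β face of the C10 ketone, which gives the anti-1,3-diol with C10–OH α (trans to the C4 methyl).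

Step 7
Reactants: 9 8β,10α-diol
Product: 10 C10 tert-butyldimethylsilyl ether of 9 (C8–OH free)
Conditions: TBSCl, imidazole, 4-(dimethylamino)pyridine (cat.), DMF, 40 °C
Reagents that add atoms: tert-butyldimethylsilyl chloride, CC(C)(C)[Si](C)(C)Cl
Why: Silyl ether formation distinguishes the secondary C10 hydroxyl from the hindered tertiary C8 hydroxyl, which stays free as the later directing group.

Step 8
Reactants: 10 C10 tert-butyldimethylsilyl ether of 9
Product: 11 allylic alcohol with C5(H)=C6 (C8–OH β, C10–OTBS α, ring A silyl enol ether)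
Conditions: Pd(OAc)2 (5 mol%), PPh3 (10 mol%), HCO2H, Et3N, DMF, 60 °C
Reagents that add atoms: none
Why: Palladium-catalysed formate reduction of an enol triflate: oxidative addition of the C5–OTf bond to zerovalent palladium, formate exchange, loss of CO2 and reductive elimination replace the triflate by hydrogen and give the C5=C6 alkene at the position fixed by the triflate, while the silyl enol ether and the tertiary allylic alcohol are inert.

Step 9
Reactants: 11 allylic alcohol with C5(H)=C6
Product: 12 ring A enol triflate C1(CH3)=C2(OTf) of 11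
Conditions: CsF, PhN(SO2CF3)2, DME, rt
Reagents that add atoms: N-phenylbis(trifluoromethanesulfonimide), O=S(=O)(N(c1ccccc1)S(=O)(=O)C(F)(F)F)C(F)(F)F
Why: Silyl enol ether to enol triflate exchange: fluoride releases the regiodefined caesium enolate, which is trapped on oxygen, so the future C1=C2 alkene becomes an electron-poor vinyl triflate that OsO4 will not attack.

Step 10
Reactants: 12 ring A enol triflate of 11
Product: 14 5β,6β,8β-triol, via osmate ester 13 (not isolated)
Conditions: OsO4 (1.05 equiv), Me2NCH2CH2NMe2, CH2Cl2, −78 °C; then aq. Na2SO3, THF, 50 °C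
Reagents that add atoms: osmium tetroxide, O=[Os](=O)(=O)=O
Why: Hydroxyl-directed dihydroxylation: the pseudoaxial C8 hydroxyl hydrogen-bonds to an oxo ligand of the OsO4–diamine complex and steers the suprafacial [3+2] addition to the β face of C5=C6, so that C5–OH and C6–OH are formed cis to each other, to C8–OH and to the C4 methyl (cis-decalin), and reductive hydrolysis of the osmate ester frees the triol.

Step 11
Reactants: 14 5β,6β,8β-triol
Product: 15 cis-decalin C6-hydroxy C5-mesylate (C5–OMs β, C6–OH β, C8–OH β, C10–OTBS α, C1(CH3)=C2(OTf))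
Conditions: MsCl, Et3N, CH2Cl2, −20 °C
Reagents that add atoms: methanesulfonyl chloride, CS(=O)(=O)Cl
Why: Mesylate formation through sulfene is selective for the only secondary hydroxyl (C5, equatorial) over the two tertiary ones and leaves the C5 configuration unchanged, since the C–O bond is not broken.

Step 12
Reactants: 15 cis-decalin C6-hydroxy C5-mesylate
Product: 16 trans-fused C6-keto hydroazulene (C4–CH3 β, C5–H α, C8–OH β, C10–OTBS α, C1(CH3)=C2(OTf))
Conditions: Et3Al (3 equiv), CH2Cl2, −78 to −20 °C; aq. sodium potassium tartrate (KNaC4H4O6) work-up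
Reagents that add atoms: none
Why: Et3Al converts the tertiary hydroxyls into aluminium alkoxides and activates the equatorial C5 mesylate, which leaves while the antiperiplanar C4–C6 ring bond shifts to C5 in one concerted suprafacial 1,2-shift that turns C6 into the ketone (semipinacol rearrangement of a 1,2-diol monosulfonate, the organoaluminium-promoted pinacol-type shift). No ring is closed end to end: through this single shift ring B contracts from six to five members (C4–C5–C8–C9–C10) and ring A expands from six to seven (C1–C2–C3–C4–C5–C6–C7). C5 is the only new stereocentre and is set by inversion at the β-mesylate carbon, so C5–H ends trans to the C4 methyl (trans fusion), while the migrating C4 keeps its configuration. In the chair that holds isopropyl, silyloxy, methyl and mesylate equatorial, the C5–O bond is antiperiplanar to the ring bonds C6–C4 and C8–C9 but gauche to C6–C7, which excludes a C7 shift. Of the two aligned bonds the fully substituted C4 migrates in preference to the C9 methylene (higher migratory aptitude), and the cis relationship of both tertiary oxygens to the mesylate rules out epoxide formation.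

Step 13
Reactants: 16 trans-fused C6-keto hydroazulene
Product: 17 6α,8β-diol (C10–OTBS α, C1(CH3)=C2(OTf))
Conditions: Me4NBH(OAc)3, AcOH–MeCN, −20 °C
Reagents that add atoms: none
Why: Evans–Saksena reduction: boron bound to the β C8 hydroxyl delivers hydride to the β face of the C6 ketone, which sets the 1,3-anti 6α-carbinol, whereas external hydride would approach anti to the angular methyl and give the 6β epimer.

Step 14
Reactants: 17 6α,8β-diol
Product: 18 C1=C2 alkene 6α,8β-diol (C10–OTBS α)
Conditions: Pd(OAc)2 (5 mol%), PPh3 (10 mol%), HCO2H, Et3N, DMF, 60 °C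
Reagents that add atoms: none
Why: Palladium-catalysed formate reduction of the enol triflate (oxidative addition to zerovalent palladium, decarboxylative hydride transfer, reductive elimination) unveils the C1=C2 alkene at the position fixed in step 2 without affecting the alcohols or the silyl ether.

Step 15
Reactants: 19 4-hydroxybenzoic acid
Product: 21 4-(tert-butyldimethylsilyloxy)benzoic acid, via silyl ester 20 (not isolated)
Conditions: TBSCl (2.3 equiv), imidazole, DMF, rt; then AcOH–THF–H2O, rt
Reagents that add atoms: tert-butyldimethylsilyl chloride, CC(C)(C)[Si](C)(C)Cl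
Why: Silyl ether protection: both the phenol and the acid are silylated and the labile silyl ester is then hydrolysed selectively, which leaves the phenol protected for the coupling.

Step 16
Reactants: 18 C1=C2 alkene 6α,8β-diol; 21 4-(tert-butyldimethylsilyloxy)benzoic acid
Product: 22 C6 4-(tert-butyldimethylsilyloxy)benzoate of 18
Conditions: DCC, 4-(dimethylamino)pyridine (cat.), CH2Cl2, rt
Reagents that add atoms: none
Why: Steglich esterification acylates the secondary C6 hydroxyl through the acylpyridinium ion while the hindered tertiary C8 hydroxyl does not react; the C6 configuration is retained because only the O–H bond is involved.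

Step 17
Reactants: 22 C6 4-(tert-butyldimethylsilyloxy)benzoate of 18
Product: 23 target
Conditions: HF·pyridine, pyridine–THF, 0 °C to rt
Reagents that add atoms: none
Why: Fluoride-mediated desilylation removes the aryl and the secondary alkyl silyl ether in one operation under pyridine-buffered conditions that spare the benzoate and the tertiary alcohol.

**Compound list**

1 | 3-methylbut-3-en-2-one | CC(=O)C(C)=C | starting material
2 | 2-methyl-3-(triisopropylsilyloxy)buta-1,3-diene | C=C(C)C(=C)O[Si](C(C)C)(C(C)C)C(C)C | intermediate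
3 | thymoquinone (2-isopropyl-5-methyl-1,4-benzoquinone) | CC1=CC(=O)C(C(C)C)=CC1=O | starting material
4 | cis-fused adduct 2-isopropyl-4a,7-dimethyl-6-(triisopropylsilyloxy)-4a,5,8,8a-tetrahydronaphthalene-1,4-dione; C4–CH3 and C6–H β | CC1=C(O[Si](C(C)C)(C(C)C)C(C)C)C[C@@]2(C)C(=O)C=C(C(C)C)C(=O)[C@H]2C1 | intermediate
5 | 8β,9β-epoxide of 4 (oxygen cis to C4–CH3 and C6–H, isopropyl α) | CC1=C(O[Si](C(C)C)(C(C)C)C(C)C)C[C@@]2(C)C(=O)[C@@H]3O[C@]3(C(C)C)C(=O)[C@H]2C1 | intermediate
6 | potassium C5 enolate of 5 (C5(OK)=C6) | CC1=C(O[Si](C(C)C)(C(C)C)C(C)C)C[C@@]2(C)C(=O)[C@@H]3O[C@]3(C(C)C)C([O-])=C2C1.[K+] | intermediate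
7 | C5 enol triflate of 5: C5(OTf)=C6, 8β,9β-epoxide, C10 ketone | CC1=C(O[Si](C(C)C)(C(C)C)C(C)C)C[C@@]2(C)C(=O)[C@@H]3O[C@]3(C(C)C)C(OS(=O)(=O)C(F)(F)F)=C2C1 | intermediate
8 | β-hydroxy ketone: C8–OH β (isopropyl α), C9H2, C10 ketone, C5(OTf)=C6 | CC1=C(O[Si](C(C)C)(C(C)C)C(C)C)C[C@@]2(C)C(=O)C[C@@](O)(C(C)C)C(OS(=O)(=O)C(F)(F)F)=C2C1 | intermediate
9 | 8β,10α-diol (anti-1,3-diol; C10–OH trans to C4–CH3) | CC1=C(O[Si](C(C)C)(C(C)C)C(C)C)C[C@@]2(C)[C@@H](O)C[C@@](O)(C(C)C)C(OS(=O)(=O)C(F)(F)F)=C2C1 | intermediate
10 | C10 tert-butyldimethylsilyl ether of 9 (C8–OH free) | CC1=C(O[Si](C(C)C)(C(C)C)C(C)C)C[C@@]2(C)[C@@H](O[Si](C)(C)C(C)(C)C)C[C@@](O)(C(C)C)C(OS(=O)(=O)C(F)(F)F)=C2C1 | intermediate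
11 | allylic alcohol: C5(H)=C6, C8–OH β, C10–OTBS α, ring A C1(CH3)=C2(OSi-iPr3) | CC1=C(O[Si](C(C)C)(C(C)C)C(C)C)C[C@@]2(C)[C@@H](O[Si](C)(C)C(C)(C)C)C[C@@](O)(C(C)C)C=C2C1 | intermediate
12 | ring A enol triflate of 11: C1(CH3)=C2(OTf), C5(H)=C6, C8–OH β, C10–OTBS α | CC1=C(OS(=O)(=O)C(F)(F)F)C[C@@]2(C)[C@@H](O[Si](C)(C)C(C)(C)C)C[C@@](O)(C(C)C)C=C2C1 | intermediate
13 | osmate ester: β-face C5,C6-glycolate of dioxoosmium (hexavalent osmium) with bound Me2NCH2CH2NMe2 | CC1=C(OS(=O)(=O)C(F)(F)F)C[C@@]2(C)[C@@H](O[Si](C)(C)C(C)(C)C)C[C@@](O)(C(C)C)[C@H](O[Os-2]3(=O)(=O)(O4)[N+](C)(C)CC[N+]3(C)C)[C@@]24C1 | intermediate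
14 | 5β,6β,8β-triol (cis-decalin; C10–OTBS α) | CC1=C(OS(=O)(=O)C(F)(F)F)C[C@@]2(C)[C@@H](O[Si](C)(C)C(C)(C)C)C[C@@](O)(C(C)C)[C@H](O)[C@@]2(O)C1 | intermediate
15 | cis-decalin C6-hydroxy C5-mesylate: C5–OMs β (H α), C6–OH β, C8–OH β, C10–OTBS α, C1(CH3)=C2(OTf) | CC1=C(OS(=O)(=O)C(F)(F)F)C[C@@]2(C)[C@@H](O[Si](C)(C)C(C)(C)C)C[C@@](O)(C(C)C)[C@H](OS(C)(=O)=O)[C@@]2(O)C1 | intermediate
16 | trans-fused C6-keto hydroazulene: C4–CH3 β, C5–H α, C8–OH β (isopropyl α), C10–OTBS α, C1(CH3)=C2(OTf) | CC1=C(OS(=O)(=O)C(F)(F)F)C[C@]2(C)[C@@H](C(=O)C1)[C@](O)(C(C)C)C[C@@H]2O[Si](C)(C)C(C)(C)C | intermediate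
17 | 6α,8β-diol of the hydroazulene (C10–OTBS α, C1(CH3)=C2(OTf)) | CC1=C(OS(=O)(=O)C(F)(F)F)C[C@]2(C)[C@@H]([C@@H](O)C1)[C@](O)(C(C)C)C[C@@H]2O[Si](C)(C)C(C)(C)C | intermediate
18 | C1=C2 alkene 6α,8β-diol (C10–OTBS α) | CC1=CC[C@]2(C)[C@@H]([C@@H](O)C1)[C@](O)(C(C)C)C[C@@H]2O[Si](C)(C)C(C)(C)C | intermediate
19 | 4-hydroxybenzoic acid | OC(=O)c1ccc(O)cc1 | starting material
20 | tert-butyldimethylsilyl 4-(tert-butyldimethylsilyloxy)benzoate | CC(C)(C)[Si](C)(C)OC(=O)c1ccc(O[Si](C)(C)C(C)(C)C)cc1 | intermediate
21 | 4-(tert-butyldimethylsilyloxy)benzoic acid | OC(=O)c1ccc(O[Si](C)(C)C(C)(C)C)cc1 | intermediate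
22 | C6 4-(tert-butyldimethylsilyloxy)benzoate of 18 | CC1=CC[C@]2(C)[C@@H]([C@@H](OC(=O)c3ccc(O[Si](C)(C)C(C)(C)C)cc3)C1)[C@](O)(C(C)C)C[C@@H]2O[Si](C)(C)C(C)(C)C | intermediate
23 | target | CC1=CC[C@]2(C)[C@@H]([C@@H](OC(=O)c3ccc(O)cc3)C1)[C@](O)(C(C)C)C[C@@H]2O | target

**Totals and risks**

Total step count: 17. Longest linear sequence: 16 steps (steps 1–14, 16 and 17, from 3-methylbut-3-en-2-one); step 15 is a one-step side branch.

The three steps most likely to fail:

Step 2. Enantioface discrimination of the catalyst-bound quinone may be incomplete, and part of the cycloaddition may take place at the isopropyl-substituted double bond. The fallback leaves the asymmetric induction to a resolution. The cycloaddition is run with the racemic catalyst, the regioisomeric adduct is removed at the stage of 4, and the sequence is taken to diol 9. The fallback sets out from 9: esterification of its secondary C10 hydroxyl with (S)-O-methylmandelic acid (DCC, 4-(dimethylamino)pyridine, CH2Cl2) gives the diastereomeric esters, from which the C10 (S)-O-methylmandelate F1 of the required series is isolated by chromatography or crystallisation. Methanolysis (K2CO3, MeOH) comes back to the route at 9 as a single enantiomer.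

Step 10. Osmylation may occur from the α face if the steric bias of the angular methyl outweighs hydrogen-bond delivery, or it may be slow at the hindered alkene. The fallback sets out from 12 and uses Woodward cis-hydroxylation (I2, AgOAc, AcOH–H2O). The iodonium ion forms on the open α face, acetate opens it from the β face, and the neighbouring acetoxy group displaces iodide through a β-face acetoxonium ion. Hydrolysis of that ion gives the C5 acetate of the β-cis diol F2, and methanolysis (K2CO3, MeOH) comes back to the route at triol 14.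

Step 12. The free tertiary aldol of the product may undergo retro-aldol cleavage or lose water under the aluminium Lewis acid, and a shift of the C9 methylene driven by the C8 oxygen may compete. The fallback sets out from 15: both tertiary hydroxyls are silylated (Me3SiOSO2CF3, 2,6-lutidine, CH2Cl2, −78 °C) to the C6,C8-bis(trimethylsilyl) ether F3. A Lewis acid-promoted semipinacol shift of this silyl ether (Et2AlCl, CH2Cl2, −78 °C) should then give the C8 trimethylsilyl ether of the ketone F4. In F4 the aldol is masked, and the shift depends more on the migrating group than on oxygen push, which favours the fully substituted C4. Mild methanolysis (citric acid, MeOH) comes back to the route at 16.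

**Further compounds**

F1 | step 2 | C10 (S)-O-methylmandelate of diol 9 | CC1=C(O[Si](C(C)C)(C(C)C)C(C)C)C[C@@]2(C)[C@@H](OC(=O)[C@@H](OC)c3ccccc3)C[C@@](O)(C(C)C)C(OS(=O)(=O)C(F)(F)F)=C2C1
F2 | step 10 | C5 acetate of triol 14 | CC1=C(OS(=O)(=O)C(F)(F)F)C[C@@]2(C)[C@@H](O[Si](C)(C)C(C)(C)C)C[C@@](O)(C(C)C)[C@H](OC(C)=O)[C@@]2(O)C1
F3 | step 12 | C6,C8-bis(trimethylsilyl) ether of mesylate 15 | CC1=C(OS(=O)(=O)C(F)(F)F)C[C@@]2(C)[C@@H](O[Si](C)(C)C(C)(C)C)C[C@@](O[Si](C)(C)C)(C(C)C)[C@H](OS(C)(=O)=O)[C@@]2(O[Si](C)(C)C)C1
F4 | step 12 | C8 trimethylsilyl ether of ketone 16 | CC1=C(OS(=O)(=O)C(F)(F)F)C[C@]2(C)[C@@H](C(=O)C1)[C@](O[Si](C)(C)C)(C(C)C)C[C@@H]2O[Si](C)(C)C(C)(C)C
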